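The benzotropolone of the alcohol half is disconnected across its seven-membered ring: the C=O beside the ring fusion, the enolic C–OH next to it, the adjoining CH, the carbon carrying C2 of the central chroman and the CH beside the other fusion atom are read as an opened oxygen-bridged adduct of a 2-benzopyrylium-4-olate and an alkyne. In one operation a rhodium carbenoid closes onto the neighbouring formyl oxygen, the ylide adds to a chiral α-silyloxy ynone (two C–C bonds, the carbocycle) and acid opens the bridge to the tropolone. The precursors are an o-formylaryl diazomethyl ketone bearing the protected epicatechin-type chroman and an (R)-ynone bearing brominated ring A; periodate cleavage of the same ketone supplies the acid half.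

Key step: step 18

Abbreviations: Bn benzyl; TBS tert-butyldimethylsilyl; TBDPS tert-butyldiphenylsilyl; ArA 2-bromo-4,6-bis(benzyloxy)phenyl; Chr (2R,3R)-3,5,7-tris(benzyloxy)chroman-2-yl, attached through C2.
Remark: meconin (6,7-dimethoxyphthalide) is taken as a purchasable starting material.
Remark: iodination of phthalide 12 is assumed to go to C4, the only free position para to an alkoxy group.
Remark: the acyl carbon of the diazoketone is carried as a phthalide carbonyl from the start and the formyl group is unveiled last by a neutral oxidation, so no strongly basic metalation is needed once the chroman exists and no hydroxyphthalide has to be activated.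
Remark: amide 7 serves twice (steps 5 and 9) and ketone 30 serves twice (steps 20 and 23); the carbonyl ylide is therefore generated in a single reaction and both halves of the ester descend from its product.

Step 1
Reactants: 1 1-bromo-3,5-bis(benzyloxy)benzene
Product: 2 1,5-bis(benzyloxy)-3-bromo-2-iodobenzene
Conditions: NIS, TFA (10 mol%), MeCN, 0 °C to rt
Reagents that add atoms: N-iodosuccinimide, O=C1CCC(=O)N1I
Why: Electrophilic aromatic iodination should go to the position para to one benzyloxy group and ortho to the other (beside bromine) rather than to the more crowded carbon between the two ethers, the site that formylation and halogenation of 1-bromo-3,5-dialkoxybenzenes take.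

Step 2
Reactants: 2 1,5-bis(benzyloxy)-3-bromo-2-iodobenzene; 3 methyl (R)-glycidate
Product: 5 methyl (2R)-3-ArA-2-hydroxypropanoate, via arylmagnesium chloride 4 (not isolated)
Conditions: i-PrMgCl·LiCl, THF, −40 °C; then CuI (10 mol%), 3, −40 to −20 °C; 1 M HCl (aq)
Reagents that add atoms: none
Why: Iodine–magnesium exchange is far faster at C–I than at C–Br and the ortho-bromoaryl Grignard reagent is stable at this temperature, and the copper-catalysed SN2 opening of the epoxide at its CH2 terminus leaves the C2 stereocentre of 3 untouched, so the α-hydroxy ester is (R).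

Step 3
Reactants: 5 methyl (2R)-3-ArA-2-hydroxypropanoate
Product: 6 (2R)-3-ArA-2-hydroxy-N-methoxy-N-methylpropanamide
Conditions: MeNH(OMe)·HCl, i-PrMgCl, THF, −20 to 0 °C; 1 M HCl (aq)
Reagents that add atoms: N,O-dimethylhydroxylamine hydrochloride, CNOC.Cl
Why: Aminolysis of the methyl ester by the chloromagnesium amide of N,O-dimethylhydroxylamine (Weinreb amide formation) proceeds with the α-hydroxyl held as its magnesium alkoxide, which shields the stereocentre from enolisation, while the electron-rich aryl bromide does not exchange with i-PrMgCl below 0 °C.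

Step 4
Reactants: 6 (2R)-3-ArA-2-hydroxy-N-methoxy-N-methylpropanamide
Product: 7 (2R)-3-ArA-2-(TBS-oxy)-N-methoxy-N-methylpropanamide
Conditions: TBSOTf, 2,6-lutidine, CH2Cl2, 0 °C
Reagents that add atoms: tert-butyldimethylsilyl trifluoromethanesulfonate, CC(C)(C)[Si](C)(C)OS(=O)(=O)C(F)(F)F
Why: Silylation of the secondary alcohol with the silyl triflate and a hindered pyridine base is a non-enolising protection that installs the bulky, non-chelating group needed later for Felkin–Anh control.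

Step 5
Reactants: 7 (2R)-3-ArA-2-(TBS-oxy)-N-methoxy-N-methylpropanamide; 8 ethynylmagnesium bromide
Product: 9 (4R)-5-ArA-4-(TBS-oxy)pent-1-yn-3-one
Conditions: THF, 0 °C; inverse quench into 1 M HCl (aq)/Et2O, −20 °C
Reagents that add atoms: none
Why: Weinreb ketone synthesis, in which the chelated tetrahedral magnesium intermediate prevents a second addition and protects the α-stereocentre until the cold acidic quench, which also keeps the liberated amine from adding to the ynone.

Step 6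
Reactants: 10 meconin (6,7-dimethoxyphthalide)
Product: 11 6,7-dihydroxyphthalide
Conditions: BBr3, CH2Cl2, −78 to 0 °C; H2O
Reagents that add atoms: none
Why: Lewis-acid O-demethylation of the two aryl methyl ethers by BBr3 should leave the lactone intact at or below 0 °C.

Step 7
Reactants: 11 6,7-dihydroxyphthalide
Product: 12 6,7-bis(benzyloxy)phthalide
Conditions: BnBr, K2CO3, DMF, 50 °C
Reagents that add atoms: benzyl bromide, BrCc1ccccc1
Why: Williamson etherification of both phenols with carbonate base, conditions under which the lactone is not opened.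

Step 8
Reactants: 12 6,7-bis(benzyloxy)phthalide
Product: 13 6,7-bis(benzyloxy)-4-iodophthalide
Conditions: NIS, TFA, MeCN, rt
Reagents that add atoms: N-iodosuccinimide, O=C1CCC(=O)N1I
Why: Electrophilic aromatic iodination at C4, the only free position para to an alkoxy group and meta to the lactone carbonyl, which is the substitution pattern that veratrole-type rings follow.

Step 9
Reactants: 13 6,7-bis(benzyloxy)-4-iodophthalide; 7 (2R)-3-ArA-2-(TBS-oxy)-N-methoxy-N-methylpropanamide
Product: 15 6,7-bis(benzyloxy)-4-[(2R)-3-ArA-2-(TBS-oxy)propanoyl]phthalide, via arylmagnesium chloride 14 (not isolated)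
Conditions: i-PrMgCl·LiCl, THF, −30 °C; then 7, −30 to 0 °C; 1 M HCl (aq), 0 °C
Reagents that add atoms: none
Why: Iodine–magnesium exchange with i-PrMgCl·LiCl tolerates ester-type carbonyls at low temperature and the arylmagnesium species adds once to the amide through the chelated tetrahedral intermediate (Weinreb ketone synthesis), the aryl bromide of 7 being inert to exchange and the silyloxy stereocentre never being enolised.

Step 10
Reactants: 15 6,7-bis(benzyloxy)-4-[(2R)-3-ArA-2-(TBS-oxy)propanoyl]phthalide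
Product: 16 6,7-bis(benzyloxy)-4-[(1R,2R)-3-ArA-1-hydroxy-2-(TBS-oxy)propyl]phthalide
Conditions: LiBH(s-Bu)3, THF, −78 °C; AcOH, −78 °C
Reagents that add atoms: none
Why: Polar Felkin–Anh reduction of the α-silyloxy ketone by the bulky, non-chelating borohydride, in which hydride attacks anti to the C–OSi bond and past the α-hydrogen, should set the carbinol centre (R), syn to the silyl ether, while the lactone is not reduced at −78 °C.

Step 11
Reactants: 16 6,7-bis(benzyloxy)-4-[(1R,2R)-3-ArA-1-hydroxy-2-(TBS-oxy)propyl]phthalide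
Product: 17 6,7-bis(benzyloxy)-4-[(2R,3R)-5,7-bis(benzyloxy)-3-(TBS-oxy)chroman-2-yl]phthalide
Conditions: Pd(OAc)2 (5 mol%), 2-(di-tert-butylphosphino)-1,1'-binaphthyl (6 mol%), Cs2CO3, toluene, 80 °C
Reagents that add atoms: none
Why: Intramolecular Buchwald–Hartwig C–O coupling of the secondary alcohol with the ring A bromide closes the six-membered pyran with retention at both stereocentres because no carbinol C–O bond is broken, the bulky electron-rich phosphine favouring C–O reductive elimination over β-hydride elimination and the insoluble carbonate keeping free alkoxide too scarce for silyl migration.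

Step 12
Reactants: 17 6,7-bis(benzyloxy)-4-[(2R,3R)-5,7-bis(benzyloxy)-3-(TBS-oxy)chroman-2-yl]phthalide
Product: 18 6,7-bis(benzyloxy)-4-[(2R,3R)-5,7-bis(benzyloxy)-3-hydroxychroman-2-yl]phthalide
Conditions: TBAF, AcOH, THF, rt to 40 °C
Reagents that add atoms: none
Why: Fluoride-mediated cleavage of the secondary silyl ether, buffered with acetic acid so that the lactone is not exposed to free alkoxide.

Step 13
Reactants: 18 6,7-bis(benzyloxy)-4-[(2R,3R)-5,7-bis(benzyloxy)-3-hydroxychroman-2-yl]phthalide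
Product: 19 6,7-bis(benzyloxy)-4-Chr-phthalide
Conditions: NaH, BnBr, n-Bu4NI (5 mol%), DMF, 0 °C to rt
Reagents that add atoms: benzyl bromide, BrCc1ccccc1
Why: Williamson etherification of the chroman 3-alkoxide installs the ether that survives the later fluoride steps and leaves in the final hydrogenolysis, the lactone having no enolisable position.

Step 14
Reactants: 19 6,7-bis(benzyloxy)-4-Chr-phthalide
Product: 22 2,3-bis(benzyloxy)-5-Chr-6-[(TBDPS-oxy)methyl]benzoic acid, via potassium hydroxy carboxylate 20 (not isolated), via bis-silyl derivative 21 (not isolated)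
Conditions: KOH, THF/MeOH/H2O, 50 °C; evaporate; TBDPSCl, imidazole, DMF, rt; K2CO3, MeOH/THF/H2O, rt; KHSO4 (aq) to pH 4
Reagents that add atoms: potassium hydroxide, [K+].[OH-]; tert-butyl(chloro)diphenylsilane, CC(C)(C)[Si](Cl)(c1ccccc1)c1ccccc1
Why: Saponification of the lactone, silylation of carboxylate and alcohol and selective cleavage of the labile silyl ester should give the acid with its hydroxymethyl group masked, the arrangement used in 2-(silyloxymethyl)benzoyl protecting-group chemistry, so that the acid cannot relactonise on activation.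

Step 15
Reactants: 22 2,3-bis(benzyloxy)-5-Chr-6-[(TBDPS-oxy)methyl]benzoic acid
Product: 24 2-diazo-1-{2,3-bis(benzyloxy)-5-Chr-6-[(TBDPS-oxy)methyl]phenyl}ethanone, via acid chloride 23 (not isolated)
Conditions: 1-chloro-N,N,2-trimethylprop-1-en-1-amine, CH2Cl2, 0 °C to rt; then CH2N2 (3 equiv), Et2O, 0 °C
Reagents that add atoms: diazomethane, C=[N+]=[N-]
Why: Arndt–Eistert-type acylation of diazomethane by the acid chloride, which is made under neutral conditions with the chloroenamine so that silyl and benzyl ethers survive, with excess diazomethane consuming the HCl.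

Step 16
Reactants: 24 2-diazo-1-{2,3-bis(benzyloxy)-5-Chr-6-[(TBDPS-oxy)methyl]phenyl}ethanone
Product: 25 2-diazo-1-[2,3-bis(benzyloxy)-5-Chr-6-(hydroxymethyl)phenyl]ethanone
Conditions: TBAF, AcOH, THF, 0 °C to rt
Reagents that add atoms: none
Why: Fluoride-mediated desilylation of the primary silyl ether under buffered conditions that an acceptor-substituted diazoketone tolerates.

Step 17
Reactants: 25 2-diazo-1-[2,3-bis(benzyloxy)-5-Chr-6-(hydroxymethyl)phenyl]ethanone
Product: 26 3,4-bis(benzyloxy)-2-(diazoacetyl)-6-Chr-benzaldehyde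
Conditions: MnO2, CH2Cl2, rt
Reagents that add atoms: none
Why: Heterogeneous MnO2 oxidation of the benzylic alcohol stops at the aldehyde and is neutral, so the diazoketone and all ethers are untouched and the o-formyl diazoketone is unveiled only immediately before use.

Step 18
Reactants: 26 3,4-bis(benzyloxy)-2-(diazoacetyl)-6-Chr-benzaldehyde; 9 (4R)-5-ArA-4-(TBS-oxy)pent-1-yn-3-one
Product: 29 3,4-bis(benzyloxy)-1-Chr-6-hydroxy-8-[(2R)-3-ArA-2-(TBS-oxy)propanoyl]-5H-benzo[7]annulen-5-one, via carbonyl ylide 27 (not isolated), via oxa-bridged cycloadduct 28 (not isolated)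
Conditions: Rh2(OAc)4 (2 mol%), 9 (1.5 equiv), CH2Cl2, 40 °C, slow addition of 26; then p-TsOH·H2O (0.3 equiv), rt
Reagents that add atoms: none
Why: Rh2(OAc)4 turns the diazo group of 26 into a rhodium carbenoid that is captured by the in-plane lone pair of the adjacent formyl oxygen to give the aromatic 2-benzopyrylium-4-olate 27, which adds to the ynone in a concerted 1,3-dipolar cycloaddition; p-TsOH then ionises the benzylic C–O bond of the bridge (cation stabilised by the para benzyloxy group) and loss of the proton from the carbinol carbon next to the ring ketone gives the tropolone, the oxidation level being already correct. The closest known reaction type is the rhodium carbenoid cyclisation–cycloaddition of o-acylaryl diazomethyl ketones with alkynes, followed by acid opening of the oxa-bridged adducts to benzotropolones. The pyrylium ring closes by attack of oxygen on the carbenoid carbon (six-membered cyclic ylide), and the seven-membered carbocycle is closed by the intermolecular cycloaddition across both ylide termini, its two C–C bonds forming in the same event. The two bridgehead stereocentres of 28 are transient and are erased on aromatisation, so no new stereocentre remains, and the silyloxy centre is carried through because neutral rhodium catalysis and brief mild acid do not enolise the ketone. The step needs capture of the carbenoid by the formyl oxygen in preference to the flanking benzyloxy oxygen and a single regiochemistry of addition: the first should be secured by closure to an aromatic, stabilised ylide within easy reach, the second by the polarised ynone whose unsubstituted terminus bonds to the nucleophilic enolate-type carbon of the ylide, while slow addition of 26 suppresses ylide dimerisation.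

Step 19
Reactants: 29 3,4-bis(benzyloxy)-1-Chr-6-hydroxy-8-[(2R)-3-ArA-2-(TBS-oxy)propanoyl]-5H-benzo[7]annulen-5-one
Product: 30 3,4,6-tris(benzyloxy)-1-Chr-8-[(2R)-3-ArA-2-(TBS-oxy)propanoyl]-5H-benzo[7]annulen-5-one
Conditions: BnBr, Ag2O, CH2Cl2, rt, dark
Reagents that add atoms: benzyl bromide, BrCc1ccccc1
Why: O-Benzylation of the silver tropolonate is a non-basic Williamson-type alkylation that masks the acidic, metal-binding tropolone hydroxyl without enolising the ketone beside the silyloxy stereocentre.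

Step 20
Reactants: 30 3,4,6-tris(benzyloxy)-1-Chr-8-[(2R)-3-ArA-2-(TBS-oxy)propanoyl]-5H-benzo[7]annulen-5-one
Product: 31 3,4,6-tris(benzyloxy)-1-Chr-8-[(1R,2R)-3-ArA-1-hydroxy-2-(TBS-oxy)propyl]-5H-benzo[7]annulen-5-one
Conditions: LiBH(s-Bu)3 (1.1 equiv), THF, −78 °C; AcOH, −78 °C
Reagents that add atoms: none
Why: Polar Felkin–Anh 1,2-reduction (hydride anti to the C–OSi bond, past the α-hydrogen) should set the carbinol centre (R), syn to the silyl ether, and the exocyclic ketone should react before the hindered, vinylogous-ester-like tropone carbonyl, whose conjugate reduction would cost the aromaticity of the seven-membered ring.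

Step 21
Reactants: 31 3,4,6-tris(benzyloxy)-1-Chr-8-[(1R,2R)-3-ArA-1-hydroxy-2-(TBS-oxy)propyl]-5H-benzo[7]annulen-5-one
Product: 32 3,4,6-tris(benzyloxy)-8-[(2R,3R)-5,7-bis(benzyloxy)-3-(TBS-oxy)chroman-2-yl]-1-Chr-5H-benzo[7]annulen-5-one
Conditions: Pd(OAc)2 (5 mol%), 2-(di-tert-butylphosphino)-1,1'-binaphthyl (6 mol%), Cs2CO3, toluene, 80 °C
Reagents that add atoms: none
Why: Intramolecular Buchwald–Hartwig C–O coupling closes the central pyran ring through the carbinol oxygen with retention at C2 and C3, giving the 2,3-cis chroman directly from the syn alcohol, as in step 11.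

Step 22
Reactants: 32 3,4,6-tris(benzyloxy)-8-[(2R,3R)-5,7-bis(benzyloxy)-3-(TBS-oxy)chroman-2-yl]-1-Chr-5H-benzo[7]annulen-5-one
Product: 33 3,4,6-tris(benzyloxy)-8-[(2R,3R)-5,7-bis(benzyloxy)-3-hydroxychroman-2-yl]-1-Chr-5H-benzo[7]annulen-5-one
Conditions: TBAF, AcOH, THF, rt to 40 °C
Reagents that add atoms: none
Why: Fluoride-mediated desilylation frees the only hydroxyl of the molecule, all others being benzyl ethers, so the esterification that follows has a single site.

Step 23
Reactants: 30 3,4,6-tris(benzyloxy)-1-Chr-8-[(2R)-3-ArA-2-(TBS-oxy)propanoyl]-5H-benzo[7]annulen-5-one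
Product: 34 3,4,6-tris(benzyloxy)-1-Chr-8-[(2R)-3-ArA-2-hydroxypropanoyl]-5H-benzo[7]annulen-5-one
Conditions: HF·pyridine, pyridine, THF, 0 °C to rt
Reagents that add atoms: none
Why: Fluoride-mediated cleavage of the secondary silyl ether under weakly acidic, non-enolising conditions should give the α-hydroxy ketone without shifting the ketol, the benzyl ethers being inert to buffered HF.

Step 24
Reactants: 34 3,4,6-tris(benzyloxy)-1-Chr-8-[(2R)-3-ArA-2-hydroxypropanoyl]-5H-benzo[7]annulen-5-one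
Product: 35 3,4,6-tris(benzyloxy)-1-Chr-5-oxo-5H-benzo[7]annulene-8-carboxylic acid (hexa-O-benzyl epitheaflavic acid)
Conditions: H5IO6 (2 equiv), THF/H2O (10:1), 0 °C to rt
Reagents that add atoms: water, O
Why: Malaprade-type periodate cleavage of the α-hydroxy ketone, in which water adds to the ketone that the electron-poor tropone ring activates, the hydrate and the neighbouring hydroxyl form a cyclic periodate ester, and its fragmentation gives the carboxylic acid and the arylacetaldehyde, while benzyl ethers, the chroman and the tropone ring are inert to periodate and the stereocentre that is destroyed is no longer needed.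

Step 25
Reactants: 33 3,4,6-tris(benzyloxy)-8-[(2R,3R)-5,7-bis(benzyloxy)-3-hydroxychroman-2-yl]-1-Chr-5H-benzo[7]annulen-5-one; 35 3,4,6-tris(benzyloxy)-1-Chr-5-oxo-5H-benzo[7]annulene-8-carboxylic acid
Product: 36 (2R,3R)-5,7-bis(benzyloxy)-2-[3,4,6-tris(benzyloxy)-1-Chr-5-oxo-5H-benzo[7]annulen-8-yl]chroman-3-yl 3,4,6-tris(benzyloxy)-1-Chr-5-oxo-5H-benzo[7]annulene-8-carboxylate
Conditions: EDC·HCl, DMAP, CH2Cl2, rt
Reagents that add atoms: none
Why: Steglich esterification (carbodiimide with DMAP as acyl-transfer catalyst) acylates the hindered chroman-3-ol without touching a stereocentre, since the alcohol C–O bond stays intact, as in the acylation of benzylated epicatechin with benzylated gallic acid.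

Step 26
Reactants: 36 (2R,3R)-5,7-bis(benzyloxy)-2-[3,4,6-tris(benzyloxy)-1-Chr-5-oxo-5H-benzo[7]annulen-8-yl]chroman-3-yl 3,4,6-tris(benzyloxy)-1-Chr-5-oxo-5H-benzo[7]annulene-8-carboxylate
Product: 37 CNP0315570.1 (target)
Conditions: H2 (1 atm), Pd(OH)2/C, THF/MeOH, rt
Reagents that add atoms: none
Why: Catalytic hydrogenolysis should remove all fourteen benzyl ethers under neutral conditions, while the ester, the chroman C–O bonds, the four stereocentres and the tropolone rings are not affected at 1 atm and room temperature.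

Compound list
1 | 1-bromo-3,5-bis(benzyloxy)benzene | Brc1cc(OCc2ccccc2)cc(OCc2ccccc2)c1 | starting material
2 | 1,5-bis(benzyloxy)-3-bromo-2-iodobenzene | Brc1cc(OCc2ccccc2)cc(OCc2ccccc2)c1I | intermediate
3 | methyl (R)-glycidate | COC(=O)[C@H]1CO1 | starting material
4 | [2-bromo-4,6-bis(benzyloxy)phenyl]magnesium chloride | Cl[Mg]c1c(Br)cc(OCc2ccccc2)cc1OCc1ccccc1 | intermediate
5 | methyl (2R)-3-ArA-2-hydroxypropanoate | COC(=O)[C@H](O)Cc1c(Br)cc(OCc2ccccc2)cc1OCc1ccccc1 | intermediate
6 | (2R)-3-ArA-2-hydroxy-N-methoxy-N-methylpropanamide | CON(C)C(=O)[C@H](O)Cc1c(Br)cc(OCc2ccccc2)cc1OCc1ccccc1 | intermediate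
7 | (2R)-3-ArA-2-(TBS-oxy)-N-methoxy-N-methylpropanamide | CON(C)C(=O)[C@H](O[Si](C)(C)C(C)(C)C)Cc1c(Br)cc(OCc2ccccc2)cc1OCc1ccccc1 | intermediate
8 | ethynylmagnesium bromide | C#C[Mg]Br | starting material
9 | (4R)-5-ArA-4-(TBS-oxy)pent-1-yn-3-one | C#CC(=O)[C@H](O[Si](C)(C)C(C)(C)C)Cc1c(Br)cc(OCc2ccccc2)cc1OCc1ccccc1 | intermediate
10 | meconin (6,7-dimethoxyphthalide) | COc1ccc2COC(=O)c2c1OC | starting material
11 | 6,7-dihydroxyphthalide | Oc1ccc2COC(=O)c2c1O | intermediate
12 | 6,7-bis(benzyloxy)phthalide | O=C1OCc2ccc(OCc3ccccc3)c(OCc3ccccc3)c12 | intermediate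
13 | 6,7-bis(benzyloxy)-4-iodophthalide | O=C1OCc2c(I)cc(OCc3ccccc3)c(OCc3ccccc3)c12 | intermediate
14 | [6,7-bis(benzyloxy)-1-oxo-1,3-dihydroisobenzofuran-4-yl]magnesium chloride | O=C1OCc2c([Mg]Cl)cc(OCc3ccccc3)c(OCc3ccccc3)c12 | intermediate
15 | 6,7-bis(benzyloxy)-4-[(2R)-3-ArA-2-(TBS-oxy)propanoyl]phthalide | O=C1OCc2c(C(=O)[C@H](O[Si](C)(C)C(C)(C)C)Cc3c(Br)cc(OCc4ccccc4)cc3OCc3ccccc3)cc(OCc3ccccc3)c(OCc3ccccc3)c12 | intermediate
16 | 6,7-bis(benzyloxy)-4-[(1R,2R)-3-ArA-1-hydroxy-2-(TBS-oxy)propyl]phthalide | O=C1OCc2c([C@@H](O)[C@H](O[Si](C)(C)C(C)(C)C)Cc3c(Br)cc(OCc4ccccc4)cc3OCc3ccccc3)cc(OCc3ccccc3)c(OCc3ccccc3)c12 | intermediate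
17 | 6,7-bis(benzyloxy)-4-[(2R,3R)-5,7-bis(benzyloxy)-3-(TBS-oxy)chroman-2-yl]phthalide | O=C1OCc2c([C@H]3Oc4cc(OCc5ccccc5)cc(OCc5ccccc5)c4C[C@H]3O[Si](C)(C)C(C)(C)C)cc(OCc3ccccc3)c(OCc3ccccc3)c12 | intermediate
18 | 6,7-bis(benzyloxy)-4-[(2R,3R)-5,7-bis(benzyloxy)-3-hydroxychroman-2-yl]phthalide | O=C1OCc2c([C@H]3Oc4cc(OCc5ccccc5)cc(OCc5ccccc5)c4C[C@H]3O)cc(OCc3ccccc3)c(OCc3ccccc3)c12 | intermediate
19 | 6,7-bis(benzyloxy)-4-Chr-phthalide | O=C1OCc2c([C@H]3Oc4cc(OCc5ccccc5)cc(OCc5ccccc5)c4C[C@H]3OCc3ccccc3)cc(OCc3ccccc3)c(OCc3ccccc3)c12 | intermediate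
20 | potassium 2,3-bis(benzyloxy)-5-Chr-6-(hydroxymethyl)benzoate | [K+].[O-]C(=O)c1c(OCc2ccccc2)c(OCc2ccccc2)cc([C@H]3Oc4cc(OCc5ccccc5)cc(OCc5ccccc5)c4C[C@H]3OCc3ccccc3)c1CO | intermediate
21 | tert-butyldiphenylsilyl 2,3-bis(benzyloxy)-5-Chr-6-[(TBDPS-oxy)methyl]benzoate | CC(C)(C)[Si](OC(=O)c1c(OCc2ccccc2)c(OCc2ccccc2)cc([C@H]3Oc4cc(OCc5ccccc5)cc(OCc5ccccc5)c4C[C@H]3OCc3ccccc3)c1CO[Si](c1ccccc1)(c1ccccc1)C(C)(C)C)(c1ccccc1)c1ccccc1 | intermediate
22 | 2,3-bis(benzyloxy)-5-Chr-6-[(TBDPS-oxy)methyl]benzoic acid | OC(=O)c1c(OCc2ccccc2)c(OCc2ccccc2)cc([C@H]3Oc4cc(OCc5ccccc5)cc(OCc5ccccc5)c4C[C@H]3OCc3ccccc3)c1CO[Si](c1ccccc1)(c1ccccc1)C(C)(C)C | intermediate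
23 | 2,3-bis(benzyloxy)-5-Chr-6-[(TBDPS-oxy)methyl]benzoyl chloride | ClC(=O)c1c(OCc2ccccc2)c(OCc2ccccc2)cc([C@H]3Oc4cc(OCc5ccccc5)cc(OCc5ccccc5)c4C[C@H]3OCc3ccccc3)c1CO[Si](c1ccccc1)(c1ccccc1)C(C)(C)C | intermediate
24 | 2-diazo-1-{2,3-bis(benzyloxy)-5-Chr-6-[(TBDPS-oxy)methyl]phenyl}ethanone | [N-]=[N+]=CC(=O)c1c(OCc2ccccc2)c(OCc2ccccc2)cc([C@H]3Oc4cc(OCc5ccccc5)cc(OCc5ccccc5)c4C[C@H]3OCc3ccccc3)c1CO[Si](c1ccccc1)(c1ccccc1)C(C)(C)C | intermediate
25 | 2-diazo-1-[2,3-bis(benzyloxy)-5-Chr-6-(hydroxymethyl)phenyl]ethanone | [N-]=[N+]=CC(=O)c1c(OCc2ccccc2)c(OCc2ccccc2)cc([C@H]3Oc4cc(OCc5ccccc5)cc(OCc5ccccc5)c4C[C@H]3OCc3ccccc3)c1CO | intermediate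
26 | 3,4-bis(benzyloxy)-2-(diazoacetyl)-6-Chr-benzaldehyde (o-formylaryl diazomethyl ketone) | [N-]=[N+]=CC(=O)c1c(OCc2ccccc2)c(OCc2ccccc2)cc([C@H]3Oc4cc(OCc5ccccc5)cc(OCc5ccccc5)c4C[C@H]3OCc3ccccc3)c1C=O | intermediate
27 | 5,6-bis(benzyloxy)-8-Chr-2-benzopyrylium-4-olate (carbonyl ylide) | [O-]C1=C[O+]=Cc2c([C@H]3Oc4cc(OCc5ccccc5)cc(OCc5ccccc5)c4C[C@H]3OCc3ccccc3)cc(OCc3ccccc3)c(OCc3ccccc3)c12 | intermediate
28 | 3,4-bis(benzyloxy)-1-Chr-8-[(2R)-3-ArA-2-(TBS-oxy)propanoyl]-6,9-dihydro-6,9-epoxy-5H-benzo[7]annulen-5-one (both bridgehead epimers) | O=C1c2c(OCc3ccccc3)c(OCc3ccccc3)cc([C@H]3Oc4cc(OCc5ccccc5)cc(OCc5ccccc5)c4C[C@H]3OCc3ccccc3)c2C2OC1C=C2C(=O)[C@H](O[Si](C)(C)C(C)(C)C)Cc1c(Br)cc(OCc2ccccc2)cc1OCc1ccccc1 | intermediate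
29 | 3,4-bis(benzyloxy)-1-Chr-6-hydroxy-8-[(2R)-3-ArA-2-(TBS-oxy)propanoyl]-5H-benzo[7]annulen-5-one | Brc1cc(OCc2ccccc2)cc(OCc2ccccc2)c1C[C@@H](O[Si](C)(C)C(C)(C)C)C(=O)c1cc(O)c(=O)c2c(OCc3ccccc3)c(OCc3ccccc3)cc([C@H]3Oc4cc(OCc5ccccc5)cc(OCc5ccccc5)c4C[C@H]3OCc3ccccc3)c2c1 | intermediate
30 | 3,4,6-tris(benzyloxy)-1-Chr-8-[(2R)-3-ArA-2-(TBS-oxy)propanoyl]-5H-benzo[7]annulen-5-one | Brc1cc(OCc2ccccc2)cc(OCc2ccccc2)c1C[C@@H](O[Si](C)(C)C(C)(C)C)C(=O)c1cc(OCc3ccccc3)c(=O)c2c(OCc3ccccc3)c(OCc3ccccc3)cc([C@H]3Oc4cc(OCc5ccccc5)cc(OCc5ccccc5)c4C[C@H]3OCc3ccccc3)c2c1 | intermediate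
31 | 3,4,6-tris(benzyloxy)-1-Chr-8-[(1R,2R)-3-ArA-1-hydroxy-2-(TBS-oxy)propyl]-5H-benzo[7]annulen-5-one | Brc1cc(OCc2ccccc2)cc(OCc2ccccc2)c1C[C@@H](O[Si](C)(C)C(C)(C)C)[C@H](O)c1cc(OCc3ccccc3)c(=O)c2c(OCc3ccccc3)c(OCc3ccccc3)cc([C@H]3Oc4cc(OCc5ccccc5)cc(OCc5ccccc5)c4C[C@H]3OCc3ccccc3)c2c1 | intermediate
32 | 3,4,6-tris(benzyloxy)-8-[(2R,3R)-5,7-bis(benzyloxy)-3-(TBS-oxy)chroman-2-yl]-1-Chr-5H-benzo[7]annulen-5-one | CC(C)(C)[Si](C)(C)O[C@@H]1Cc2c(OCc3ccccc3)cc(OCc3ccccc3)cc2O[C@@H]1c1cc(OCc2ccccc2)c(=O)c2c(OCc3ccccc3)c(OCc3ccccc3)cc([C@H]3Oc4cc(OCc5ccccc5)cc(OCc5ccccc5)c4C[C@H]3OCc3ccccc3)c2c1 | intermediate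
33 | 3,4,6-tris(benzyloxy)-8-[(2R,3R)-5,7-bis(benzyloxy)-3-hydroxychroman-2-yl]-1-Chr-5H-benzo[7]annulen-5-one | O[C@@H]1Cc2c(OCc3ccccc3)cc(OCc3ccccc3)cc2O[C@@H]1c1cc(OCc2ccccc2)c(=O)c2c(OCc3ccccc3)c(OCc3ccccc3)cc([C@H]3Oc4cc(OCc5ccccc5)cc(OCc5ccccc5)c4C[C@H]3OCc3ccccc3)c2c1 | intermediate
34 | 3,4,6-tris(benzyloxy)-1-Chr-8-[(2R)-3-ArA-2-hydroxypropanoyl]-5H-benzo[7]annulen-5-one | Brc1cc(OCc2ccccc2)cc(OCc2ccccc2)c1C[C@@H](O)C(=O)c1cc(OCc3ccccc3)c(=O)c2c(OCc3ccccc3)c(OCc3ccccc3)cc([C@H]3Oc4cc(OCc5ccccc5)cc(OCc5ccccc5)c4C[C@H]3OCc3ccccc3)c2c1 | intermediate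
35 | 3,4,6-tris(benzyloxy)-1-Chr-5-oxo-5H-benzo[7]annulene-8-carboxylic acid (hexa-O-benzyl epitheaflavic acid) | OC(=O)c1cc(OCc2ccccc2)c(=O)c2c(OCc3ccccc3)c(OCc3ccccc3)cc([C@H]3Oc4cc(OCc5ccccc5)cc(OCc5ccccc5)c4C[C@H]3OCc3ccccc3)c2c1 | intermediate
36 | (2R,3R)-5,7-bis(benzyloxy)-2-[3,4,6-tris(benzyloxy)-1-Chr-5-oxo-5H-benzo[7]annulen-8-yl]chroman-3-yl 3,4,6-tris(benzyloxy)-1-Chr-5-oxo-5H-benzo[7]annulene-8-carboxylate | O=C(O[C@@H]1Cc2c(OCc3ccccc3)cc(OCc3ccccc3)cc2O[C@@H]1c1cc(OCc2ccccc2)c(=O)c2c(OCc3ccccc3)c(OCc3ccccc3)cc([C@H]3Oc4cc(OCc5ccccc5)cc(OCc5ccccc5)c4C[C@H]3OCc3ccccc3)c2c1)c1cc(OCc2ccccc2)c(=O)c2c(OCc3ccccc3)c(OCc3ccccc3)cc([C@H]3Oc4cc(OCc5ccccc5)cc(OCc5ccccc5)c4C[C@H]3OCc3ccccc3)c2c1 | intermediate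
37 | CNP0315570.1 | O=C(O[C@@H]1Cc2c(O)cc(O)cc2O[C@@H]1c1cc(O)c(=O)c2c(O)c(O)cc([C@H]3Oc4cc(O)cc(O)c4C[C@H]3O)c2c1)c1cc(O)c(=O)c2c(O)c(O)cc([C@H]3Oc4cc(O)cc(O)c4C[C@H]3O)c2c1 | target

Total step count: 26. Longest linear sequence: 20 steps (1 → 2 → 5 → 6 → 7 → 15 → 16 → 17 → 18 → 19 → 22 → 24 → 25 → 26 → 29 → 30 → 31 → 32 → 33 → 36 → 37).

Steps most likely to fail

Step 18. The rhodium carbenoid may be intercepted by the flanking benzyloxy oxygen (oxonium ylide formation followed by a 1,2-benzyl shift), or the ylide may dimerise faster than it adds to the hindered ynone. The fallback generates the same ylide without a carbenoid and sets out from 26. HClO4 (catalytic) in aqueous dioxane should hydrolyse the diazoketone to the hydroxymethyl ketone, which closes onto the neighbouring aldehyde to give the lactol 5,6-bis(benzyloxy)-8-Chr-1-hydroxyisochroman-4-one F1. Ac2O and pyridine should convert it into 5,6-bis(benzyloxy)-8-Chr-4-oxoisochroman-1-yl acetate F2. Et3N in MeCN at 60 °C with 9 present should eliminate acetic acid, the benzo counterpart of the acetoxypyranone route to oxidopyrylium ylides, and so comes back to the route at ylide 27, which adds to 9 and is opened with p-TsOH as in step 18.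

Step 9. The arylmagnesium species may attack the lactone carbonyl of a second molecule, or the iodine–magnesium exchange may stay incomplete, while addition to the hindered amide is slow. The fallback sets out from 7. i-Bu2AlH in CH2Cl2 at −78 °C should reduce the amide to the aldehyde (2R)-3-ArA-2-(TBS-oxy)propanal F3. Arylmagnesium chloride 14, made from 13 as in step 9, should add to F3 at −60 °C, far below the temperature at which a lactone is attacked, to give 6,7-bis(benzyloxy)-4-[(2R)-3-ArA-1-hydroxy-2-(TBS-oxy)propyl]phthalide F4 as a mixture of carbinol epimers. Dess–Martin periodinane should oxidise both epimers to ketone 15, where the route is rejoined.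

Step 26. Hydrogenation may run on into the tropolone rings, or the debenzylation may stall because the liberated tropolones bind the palladium surface. The fallback is a non-reductive Lewis-acid debenzylation that sets out from 36: BCl3 with pentamethylbenzene as benzyl-cation scavenger, CH2Cl2, −78 to −20 °C, then methanol quench, should give 37 directly. No further compound arises (none F0).

Further compounds
F1 | step 18 | 5,6-bis(benzyloxy)-8-Chr-1-hydroxyisochroman-4-one (lactol, both C1 epimers) | O=C1COC(O)c2c([C@H]3Oc4cc(OCc5ccccc5)cc(OCc5ccccc5)c4C[C@H]3OCc3ccccc3)cc(OCc3ccccc3)c(OCc3ccccc3)c12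
F2 | step 18 | 5,6-bis(benzyloxy)-8-Chr-4-oxoisochroman-1-yl acetate (both C1 epimers) | O=C1COC(OC(C)=O)c2c([C@H]3Oc4cc(OCc5ccccc5)cc(OCc5ccccc5)c4C[C@H]3OCc3ccccc3)cc(OCc3ccccc3)c(OCc3ccccc3)c12
F3 | step 9 | (2R)-3-ArA-2-(TBS-oxy)propanal | O=C[C@H](O[Si](C)(C)C(C)(C)C)Cc1c(Br)cc(OCc2ccccc2)cc1OCc1ccccc1
F4 | step 9 | 6,7-bis(benzyloxy)-4-[(2R)-3-ArA-1-hydroxy-2-(TBS-oxy)propyl]phthalide (both carbinol epimers) | O=C1OCc2c(C(O)[C@H](O[Si](C)(C)C(C)(C)C)Cc3c(Br)cc(OCc4ccccc4)cc3OCc3ccccc3)cc(OCc3ccccc3)c(OCc3ccccc3)c12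
F0 | step 26 | none | none
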